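## Structural features

The target is an acyclic, fully saturated C8 chain (labelled C1 to C8 from the oxirane CH2 to the CH2Cl group) with methyl branches on C3 and C7 and a single ring, the terminal oxirane formed by C1, C2 and oxygen. C2 is bonded directly to the quaternary C3 (CH3, Cl), which is followed by C4 (CHBr), the C5 methylene, C6 (CHCl), the quaternary C7 (CH3, Br) and C8 (CH2Cl). There are five stereocentres, (2S,3R,4R,6S,7S) in this chain labelling: C2, C3 and C4 are contiguous, C6 and C7 are contiguous, and C5 insulates the two groups. The oxirane is sensitive to acid and to halide, the two tertiary halides ionise and eliminate readily, and every vicinal dihalide is open to base-induced loss of HX, so strongly basic, reducing or Lewis-acidic conditions are unwelcome late in the route. The real difficulty is regiochemical and stereochemical at once: at C6/C7 bromine sits on the more substituted carbon and chlorine on the less substituted one, the reverse of what electrophilic bromine plus chloride delivers, and C2 must be set next to a quaternary carbon with no hydroxyl handle. The key step exploits the fact that C2 is attached to a quaternary, halogen-bearing C3 carrying one small (CH3) and one large (C4) carbon substituent: as an aldehyde, C2 cannot enolise and its faces are distinguished by the C3–halogen dipole. The two halohydrin precursors (C3–Br/C4–OH and C7–Cl/C6–OH) are pseudo-mirror images, so one three-step sequence run with antipodal tartrates serves both.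

## Logic of the disconnections

**30 to 27.** The C6–Cl and C7–Br bonds are cut together by reversing a 1,2-chlorine shift through chloronium ion 29, formed from triflate 28. This is the only simple way to put bromine on the tertiary and chlorine on the secondary carbon. The gain is that the mixed dihalide becomes a chlorohydrin, 27, available from silyl ether 26. The demand is that both centres invert, that the neopentyl-type triflate ionises with participation instead of being displaced directly, and that bromide attacks C7.

**26 to 23.** The C3–Cl and C4–Br bonds are cut by the analogous bromine shift through 24 and 25. Cutting here keeps bromine on C3 in every earlier compound, which the methylene transfer needs. The gain is a bromohydrin, 23, obtained from 22 by removing the more labile silyl group. The demand is again double inversion, with chloride entering at C3 and not at C4 or at the oxirane.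

**22 to 18 and 19.** The C1–C2 and O–C1 bonds are cut (methylene transfer), which removes the ring and the C2 stereocentre and leaves a non-enolisable α-bromo aldehyde. The demand is 1,2-induction from C3 in the sense that places oxygen anti to bromine. The configurations required of 18 and 22 follow from 30 by inverting C3, C4, C6 and C7 and were checked centre by centre.

**18 to 15.** Silyl ether 18 comes from hydroxy aldehyde 17 and this from diol 16. In 16 the C3–Br bond is cut by reversing an anti opening of the cis-epoxy alcohol 15 at its tertiary carbon. The gain is that C3 and C4 both derive from one reagent-controlled epoxidation. The demand is attack at C3, not C4, with clean inversion.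

**15 to 11 and 12.** The oxirane C–O bonds of 15 are cut to the (Z)-allylic alcohol 14, and the C3=C4 bond of its precursor 13 is cut to aldehyde 11 and phosphonate 12. Aldehyde 11 comes from alkene 9 by cleaving C4=CH2. The demand is (Z)-geometry, because anti opening of a cis-epoxide is what gives the required bromohydrin.

**9 to 5.** Silyl ether 9 comes from chlorohydrin 8. The C7–Cl bond of 8 is cut to epoxy chloride 7, the C8–Cl bond of 7 to epoxy alcohol 6, and the oxirane of 6 to dienol 5. C8–Cl is installed while C7 is still an epoxide carbon, so no substitution is ever needed beside a tertiary chloride. The demand is chloride attack at C7 although the CH2Cl group weakens the tertiary bias.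

**5 to 1, 2 and 3.** The C7–CH3 and C5–C6 bonds are cut, reducing 5 to three commodity reagents. The demand, (Z)-geometry, is met by the anti-carbometalation mechanism.

## Other disconnections considered

**Alternative 1:** The cut is at C5–C6 and C4–Br. In the forward sense the α-chloro acyl radical from bromochloroacetyl imide A2, with the auxiliary enantiomer chosen for the (S) centre at C6, would add to the vinyl group of tertiary allylic chloride A1 and the chain would be carried by bromine transfer (Kharasch addition, for instance CuCl/2,2'-bipyridine or Et3B/O2), giving imide A3.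
- In its favour: it is convergent, makes a C–C bond and C4–Br in one operation, and places C3–Cl, C4–Br and C6–Cl directly in their final positions with no halogen shift and no silyl ethers. On these points it is better than the chosen plan.
- Against it: after the addition the unpaired electron sits on C4, β to C3–Cl, so loss of a chlorine atom competes with bromine transfer. C4 would be set by acyclic induction from a quaternary centre and C6 by the auxiliary in a radical step, and the α-chloro imide is epimerisable. A1 is an ionisation-prone allylic chloride.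
- The C7 carbonyl of A3 must still become C(CH3)(Br)CH2Cl, which needs two C–C bonds and a stereodefined tertiary bromide next to C6–Cl, for which no stereospecific method is evident. The oxirane must then be made from the acetonide among five halides.
- Comparison: the mechanism is radical where the chosen plan is ionic and stereospecific. The sequence to A3 is shorter, but the endgame is longer and less defined.

**Alternative 2:** The cut is at C4–C5 and C6–O. Aldoxime A4 would be converted (N-chlorosuccinimide, Et3N) into nitrile oxide A5, which would add to alkene A6 to give isoxazoline A7.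
- In its favour: two halves of similar size are joined, each already carrying its quaternary halide, and the regiochemistry of nitrile oxide addition to a monosubstituted alkene is dependable. A7 has the same C3–Br/C7–Cl pattern as the chosen precursor, so the two halogen shifts are equal in both plans. On convergence it is better, and C2 comes from the chiral pool, which is at least as certain as substrate-controlled methylene transfer.
- Against it: C6 is set by facial selection on an alkene whose allylic stereocentre carries three groups of similar size (Cl, CH3, CH2Cl). A5 is a hindered α-bromo nitrile oxide that may dimerise.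
- Reductive N–O cleavage would give hydroxy ketone A8, in which C3–Br is α to a ketone and exposed to the reductant and to retro-aldol cleavage. C4 then needs a directed reduction, and the C4 and C6 hydroxyls must be told apart before the shifts. The oxirane is again made last from an acetonide.
- Comparison: structurally it reaches the full skeleton sooner. Mechanistically its weak points lie at C6 and in functional-group tolerance, where the chosen plan relies on two reagent-controlled epoxidations.

**Alternative 3:** The cut is at C6–Cl and C7–Br, made early. Chlorohydrin 8 would be triflated and the chloronium ion opened by bromide to give dihalide A9.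
- In its favour: the mechanism is the same as in step 17, but on a small, robust substrate free of the oxirane and of the second halohydrin. No silyl group is needed on C6, which saves two steps, and a failure costs little material. On step economy and on where the risk is placed it is better than the chosen plan; on mechanism it is equal.
- Against it: the finished C6–Cl/C7–Br pair must survive chain extension. Ozonolysis of A9 would give β-chloro aldehyde A10, which can lose HCl under the basic olefination. The tertiary bromide would have to pass iBu2AlH, magnesium and titanium Lewis acids and the sulfur ylide. The homoallylic alkene of 8 could also take part in the ionisation.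
- Comparison: the chosen plan carries C6 as a base-stable silyl ether and pays with two steps and a late shift beside an oxirane. If a non-basic extension from A9 to a (Z)-2-methyl allylic alcohol were available, Alternative 3 would be preferable; cross-metathesis, the obvious candidate, favours the (E)-isomer.

Key step: step 13

## Route

Step 1
Reactants: 1 prop-2-yn-1-ol; 2 methylmagnesium bromide; 3 allyl bromide
Product: 5 (2Z)-2-methylhexa-2,5-dien-1-ol, via chelated alkenylmagnesium alkoxide 4 (not isolated)
Conditions: MeMgBr (excess), CuI (cat.), THF/Et2O, −10 °C to rt; then allyl bromide, 0 °C to rt; aq. NH4Cl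
Reagents that add atoms: none
Why: Copper-catalysed anti-carbomagnesiation of a propargylic alkoxide puts methyl on the carbinol-bearing alkyne carbon and magnesium on the terminal carbon cis to CH2O (five-membered chelate); allylation of alkenyl Grignard 4 with retention then fixes the (Z)-geometry (C8 and C5 cis) by mechanism.

Step 2
Reactants: 5 (2Z)-2-methylhexa-2,5-dien-1-ol
Product: 6 [(2S,3R)-2-methyl-3-(prop-2-en-1-yl)oxiran-2-yl]methanol
Conditions: Ti(OiPr)4, L-(+)-diethyl tartrate, t-BuOOH, 4 Å MS, CH2Cl2, −20 °C
Reagents that add atoms: tert-butyl hydroperoxide, CC(C)(C)OO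
Why: Sharpless asymmetric epoxidation: only the allylic alkene is bound to titanium, and the natural tartrate should deliver oxygen to the face that gives the (2S,3R)-oxirane, setting C6 and, provisionally, C7.

Step 3
Reactants: 6 [(2S,3R)-2-methyl-3-(prop-2-en-1-yl)oxiran-2-yl]methanol
Product: 7 (2R,3R)-2-(chloromethyl)-2-methyl-3-(prop-2-en-1-yl)oxirane
Conditions: PPh3, CCl4, NaHCO3, reflux
Reagents that add atoms: carbon tetrachloride, ClC(Cl)(Cl)Cl
Why: Appel chlorination of an epoxy alcohol (chloride displaces the alkoxyphosphonium at the primary carbon); it is done now so that C8–Cl never has to be made beside a tertiary chloride.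

Step 4
Reactants: 7 (2R,3R)-2-(chloromethyl)-2-methyl-3-(prop-2-en-1-yl)oxirane
Product: 8 (4R,5S)-5,6-dichloro-5-methylhex-1-en-4-ol
Conditions: HCl (4 M in 1,4-dioxane), CH2Cl2, −40 to 0 °C
Reagents that add atoms: hydrogen chloride, Cl
Why: Acid-mediated, borderline SN2 opening of a trisubstituted epoxide by chloride at the tertiary carbon with inversion; C6–O is untouched, so C7 becomes (S) and the chlorohydrin results.

Step 5
Reactants: 8 (4R,5S)-5,6-dichloro-5-methylhex-1-en-4-ol
Product: 9 tert-butyl{[(4R,5S)-5,6-dichloro-5-methylhex-1-en-4-yl]oxy}dimethylsilane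
Conditions: t-BuMe2SiOTf, 2,6-lutidine, CH2Cl2, −78 to 0 °C
Reagents that add atoms: tert-butyldimethylsilyl trifluoromethanesulfonate, CC(C)(C)[Si](C)(C)OS(=O)(=O)C(F)(F)F
Why: Silyl triflate with a weak hindered base silylates the hindered carbinol without forming an alkoxide that could close back onto C7–Cl.

Step 6
Reactants: 9 tert-butyl{[(4R,5S)-5,6-dichloro-5-methylhex-1-en-4-yl]oxy}dimethylsilane
Product: 11 (3R,4S)-3-[(tert-butyldimethylsilyl)oxy]-4,5-dichloro-4-methylpentanal, via 1,2,4-trioxolane ozonide 10 (not isolated)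
Conditions: O3, CH2Cl2, −78 °C; then PPh3, −78 °C to rt
Reagents that add atoms: ozone, [O-][O+]=O
Why: Ozonolysis with reductive work-up cleaves the only alkene; the β-silyloxy aldehyde has no epimerisable centre.

Step 7
Reactants: 11 (3R,4S)-3-[(tert-butyldimethylsilyl)oxy]-4,5-dichloro-4-methylpentanal; 12 ethyl 2-[bis(2,2,2-trifluoroethoxy)phosphoryl]propanoate
Product: 13 ethyl (2Z,5R,6S)-5-[(tert-butyldimethylsilyl)oxy]-6,7-dichloro-2,6-dimethylhept-2-enoate
Conditions: KN(SiMe3)2, 18-crown-6, THF, −78 °C
Reagents that add atoms: none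
Why: Still–Gennari olefination (kinetically controlled, Z-selective Horner–Wadsworth–Emmons reaction of a bis(trifluoroethyl) phosphonate) should give the (Z)-2-methyl enoate, the geometry that later leads to the required bromohydrin.

Step 8
Reactants: 13 ethyl (2Z,5R,6S)-5-[(tert-butyldimethylsilyl)oxy]-6,7-dichloro-2,6-dimethylhept-2-enoate
Product: 14 (2Z,5R,6S)-5-[(tert-butyldimethylsilyl)oxy]-6,7-dichloro-2,6-dimethylhept-2-en-1-ol
Conditions: iBu2AlH, CH2Cl2, −78 °C; Rochelle salt
Reagents that add atoms: none
Why: 1,2-Reduction of an enoate by iBu2AlH at low temperature; the alkyl chlorides and the silyl ether are inert and the alkene geometry is retained.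

Step 9
Reactants: 14 (2Z,5R,6S)-5-[(tert-butyldimethylsilyl)oxy]-6,7-dichloro-2,6-dimethylhept-2-en-1-ol
Product: 15 [(2R,3S)-3-{(2R,3S)-2-[(tert-butyldimethylsilyl)oxy]-3,4-dichloro-3-methylbutyl}-2-methyloxiran-2-yl]methanol
Conditions: Ti(OiPr)4, D-(−)-diethyl tartrate, t-BuOOH, 4 Å MS, CH2Cl2, −20 °C
Reagents that add atoms: tert-butyl hydroperoxide, CC(C)(C)OO
Why: Second Sharpless asymmetric epoxidation under reagent control; the unnatural tartrate should give the (2R,3S)-oxirane, the sense opposite to step 2, setting C4 and, provisionally, C3.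

Step 10
Reactants: 15 [(2R,3S)-3-{(2R,3S)-2-[(tert-butyldimethylsilyl)oxy]-3,4-dichloro-3-methylbutyl}-2-methyloxiran-2-yl]methanol
Product: 16 (2S,3S,5R,6S)-2-bromo-5-[(tert-butyldimethylsilyl)oxy]-6,7-dichloro-2,6-dimethylheptane-1,3-diol
Conditions: MgBr2·OEt2, Et2O, −20 to 0 °C; aq. NH4Cl
Reagents that add atoms: magnesium bromide diethyl etherate, [Mg+2].[Br-].[Br-].CCOCC
Why: Lewis-acid-assisted anti opening of a trisubstituted epoxide by bromide at the tertiary carbon (Markovnikov sense) with inversion; C4–O is retained, so the C3-bromo C4-carbinol is obtained with both centres defined.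

Step 11
Reactants: 16 (2S,3S,5R,6S)-2-bromo-5-[(tert-butyldimethylsilyl)oxy]-6,7-dichloro-2,6-dimethylheptane-1,3-diol
Product: 17 (2R,3S,5R,6S)-2-bromo-5-[(tert-butyldimethylsilyl)oxy]-6,7-dichloro-3-hydroxy-2,6-dimethylheptanal
Conditions: TEMPO (2,2,6,6-tetramethylpiperidin-1-oxyl, cat.), PhI(OAc)2, CH2Cl2, rt
Reagents that add atoms: none
Why: Oxoammonium (TEMPO) oxidation selects the primary alcohol over the hindered secondary one; the aldehyde cannot enolise or eliminate because C3 is quaternary.

Step 12
Reactants: 17 (2R,3S,5R,6S)-2-bromo-5-[(tert-butyldimethylsilyl)oxy]-6,7-dichloro-3-hydroxy-2,6-dimethylheptanal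
Product: 18 (2R,3S,5R,6S)-2-bromo-5-[(tert-butyldimethylsilyl)oxy]-6,7-dichloro-2,6-dimethyl-3-[(triethylsilyl)oxy]heptanal
Conditions: Et3SiOTf, 2,6-lutidine, CH2Cl2, −78 °C
Reagents that add atoms: triethylsilyl trifluoromethanesulfonate, CC[Si](CC)(CC)OS(=O)(=O)C(F)(F)F
Why: Silylation of the C4 hydroxyl prevents alkoxide formation beside C3–Br in the basic key step; triethylsilyl is chosen so that it can later be removed before the tert-butyldimethylsilyl group.

Step 13
Reactants: 18 (2R,3S,5R,6S)-2-bromo-5-[(tert-butyldimethylsilyl)oxy]-6,7-dichloro-2,6-dimethyl-3-[(triethylsilyl)oxy]heptanal; 19 trimethylsulfonium iodide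
Product: 22 (2S)-2-[(2S,3S,5R,6S)-2-bromo-5-[(tert-butyldimethylsilyl)oxy]-6,7-dichloro-6-methyl-3-[(triethylsilyl)oxy]heptan-2-yl]oxirane, via dimethylsulfonium methylide 20 (not isolated), via sulfonium alkoxide betaine 21 (not isolated)
Conditions: 19, n-BuLi, THF, −10 °C; then 18, −78 to 0 °C
Reagents that add atoms: none
Why: Ylide 20 adds through carbon to the C2 carbonyl of 18 to give betaine 21, whose alkoxide displaces dimethyl sulfide from C1, forming C1–C2 and O–C1. The closest known reaction type is Corey–Chaykovsky methylene transfer to α-halo aldehydes. The oxirane closes in a 3-exo-tet mode. The new stereocentre C2 is controlled by C3 through the Cornforth conformer, in which the carbonyl is anti to the C3–Br bond; the ylide then passes the methyl group and not the branched, silyloxy-bearing C4, which places oxygen anti to bromine and should give (2S). The polar Felkin–Anh model predicts the same face. The step needs chemoselectivity for carbonyl addition over attack at bromine or loss of HBr; this is served by the absence of an α-hydrogen, the low temperature, the fast addition of the unstabilised ylide and the fact that the primary sulfonium is the only good leaving group within reach of the alkoxide. The oxygen/bromine relationship made here becomes the oxygen/chlorine relationship of the target when chloride enters C3 with inversion in step 15.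

Step 14
Reactants: 22 (2S)-2-[(2S,3S,5R,6S)-2-bromo-5-[(tert-butyldimethylsilyl)oxy]-6,7-dichloro-6-methyl-3-[(triethylsilyl)oxy]heptan-2-yl]oxirane
Product: 23 (2R,3S,5R,6S)-2-bromo-5-[(tert-butyldimethylsilyl)oxy]-6,7-dichloro-6-methyl-2-[(2S)-oxiran-2-yl]heptan-3-ol
Conditions: pyridinium p-toluenesulfonate (cat.), MeOH/CH2Cl2, 0 °C
Reagents that add atoms: none
Why: Mild acid-catalysed methanolysis removes the triethylsilyl ether selectively; the tert-butyldimethylsilyl ether and the electron-poor oxirane (next to a C–Br carbon) should survive.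

Step 15
Reactants: 23 (2R,3S,5R,6S)-2-bromo-5-[(tert-butyldimethylsilyl)oxy]-6,7-dichloro-6-methyl-2-[(2S)-oxiran-2-yl]heptan-3-ol
Product: 26 (2S)-2-[(2R,3R,5R,6S)-3-bromo-5-[(tert-butyldimethylsilyl)oxy]-2,6,7-trichloro-6-methylheptan-2-yl]oxirane, via C4 triflate 24 (not isolated), via bromonium ion 25 (not isolated)
Conditions: Tf2O, 2,6-di-tert-butyl-4-methylpyridine, CH2Cl2, −78 °C; then Bu4NCl, −78 to 0 °C
Reagents that add atoms: tetrabutylammonium chloride, CCCC[N+](CCCC)(CCCC)CCCC.[Cl-]
Why: Neighbouring-bromine participation in the ionisation of the β-bromo triflate gives bromonium ion 25 with inversion at C4, and chloride opens it at the tertiary C3 anti to bromine with inversion, a known haliranium capture; direct displacement at the neopentyl-type C4 is slow, so C3 and C4 should both become (R).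

Step 16
Reactants: 26 (2S)-2-[(2R,3R,5R,6S)-3-bromo-5-[(tert-butyldimethylsilyl)oxy]-2,6,7-trichloro-6-methylheptan-2-yl]oxirane
Product: 27 (2S,3R,5R,6R)-5-bromo-1,2,6-trichloro-2-methyl-6-[(2S)-oxiran-2-yl]heptan-3-ol
Conditions: HF·pyridine, pyridine, THF, 0 °C to rt
Reagents that add atoms: none
Why: Buffered acidic fluoride removes the hindered silyl ether without forming an alkoxide that could displace C7–Cl or C4–Br; the oxirane is deactivated towards acid by the adjacent C–Cl carbon.

Step 17
Reactants: 27 (2S,3R,5R,6R)-5-bromo-1,2,6-trichloro-2-methyl-6-[(2S)-oxiran-2-yl]heptan-3-ol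
Product: 30 (2S)-2-[(2R,3R,5S,6S)-3,6-dibromo-2,5,7-trichloro-6-methylheptan-2-yl]oxirane, via C6 triflate 28 (not isolated), via chloronium ion 29 (not isolated)
Conditions: Tf2O, 2,6-di-tert-butyl-4-methylpyridine, CH2Cl2, −78 °C; then Bu4NBr, −78 to 0 °C
Reagents that add atoms: tetrabutylammonium bromide, CCCC[N+](CCCC)(CCCC)CCCC.[Br-]
Why: Neighbouring-chlorine participation in β-chloroalkyl sulfonate ionisation gives chloronium ion 29 with inversion at C6, and bromide opens it at the tertiary C7 with inversion, moving chlorine to C6 and placing bromine on C7; both centres should become (S), completing the target.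

## Compound list

1 | prop-2-yn-1-ol | C#CCO | starting material
2 | methylmagnesium bromide | C[Mg]Br | starting material
3 | allyl bromide | C=CCBr | starting material
4 | chelated alkenylmagnesium alkoxide, bromomagnesium (2Z)-3-(bromomagnesio)-2-methylprop-2-en-1-olate | Br[Mg]/C=C(/C)CO[Mg]Br | intermediate
5 | (2Z)-2-methylhexa-2,5-dien-1-ol | OC/C(C)=C\CC=C | intermediate
6 | [(2S,3R)-2-methyl-3-(prop-2-en-1-yl)oxiran-2-yl]methanol | C=CC[C@H]1O[C@@]1(C)CO | intermediate
7 | (2R,3R)-2-(chloromethyl)-2-methyl-3-(prop-2-en-1-yl)oxirane | C=CC[C@H]1O[C@@]1(C)CCl | intermediate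
8 | (4R,5S)-5,6-dichloro-5-methylhex-1-en-4-ol | C=CC[C@@H](O)[C@](C)(Cl)CCl | intermediate
9 | tert-butyl{[(4R,5S)-5,6-dichloro-5-methylhex-1-en-4-yl]oxy}dimethylsilane | C=CC[C@@H](O[Si](C)(C)C(C)(C)C)[C@](C)(Cl)CCl | intermediate
10 | 1,2,4-trioxolane ozonide of 9, 3-{(2R,3S)-2-[(tert-butyldimethylsilyl)oxy]-3,4-dichloro-3-methylbutyl}-1,2,4-trioxolane | C1OOC(O1)C[C@@H](O[Si](C)(C)C(C)(C)C)[C@](C)(Cl)CCl | intermediate
11 | (3R,4S)-3-[(tert-butyldimethylsilyl)oxy]-4,5-dichloro-4-methylpentanal | O=CC[C@@H](O[Si](C)(C)C(C)(C)C)[C@](C)(Cl)CCl | intermediate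
12 | ethyl 2-[bis(2,2,2-trifluoroethoxy)phosphoryl]propanoate | CCOC(=O)C(C)P(=O)(OCC(F)(F)F)OCC(F)(F)F | starting material
13 | ethyl (2Z,5R,6S)-5-[(tert-butyldimethylsilyl)oxy]-6,7-dichloro-2,6-dimethylhept-2-enoate | CCOC(=O)/C(C)=C\C[C@@H](O[Si](C)(C)C(C)(C)C)[C@](C)(Cl)CCl | intermediate
14 | (2Z,5R,6S)-5-[(tert-butyldimethylsilyl)oxy]-6,7-dichloro-2,6-dimethylhept-2-en-1-ol | OC/C(C)=C\C[C@@H](O[Si](C)(C)C(C)(C)C)[C@](C)(Cl)CCl | intermediate
15 | [(2R,3S)-3-{(2R,3S)-2-[(tert-butyldimethylsilyl)oxy]-3,4-dichloro-3-methylbutyl}-2-methyloxiran-2-yl]methanol | OC[C@@]1(C)O[C@H]1C[C@@H](O[Si](C)(C)C(C)(C)C)[C@](C)(Cl)CCl | intermediate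
16 | (2S,3S,5R,6S)-2-bromo-5-[(tert-butyldimethylsilyl)oxy]-6,7-dichloro-2,6-dimethylheptane-1,3-diol | OC[C@](C)(Br)[C@@H](O)C[C@@H](O[Si](C)(C)C(C)(C)C)[C@](C)(Cl)CCl | intermediate
17 | (2R,3S,5R,6S)-2-bromo-5-[(tert-butyldimethylsilyl)oxy]-6,7-dichloro-3-hydroxy-2,6-dimethylheptanal | O=C[C@](C)(Br)[C@@H](O)C[C@@H](O[Si](C)(C)C(C)(C)C)[C@](C)(Cl)CCl | intermediate
18 | (2R,3S,5R,6S)-2-bromo-5-[(tert-butyldimethylsilyl)oxy]-6,7-dichloro-2,6-dimethyl-3-[(triethylsilyl)oxy]heptanal | O=C[C@](C)(Br)[C@@H](O[Si](CC)(CC)CC)C[C@@H](O[Si](C)(C)C(C)(C)C)[C@](C)(Cl)CCl | intermediate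
19 | trimethylsulfonium iodide | C[S+](C)C.[I-] | starting material
20 | dimethylsulfonium methylide | [CH2-][S+](C)C | intermediate
21 | sulfonium alkoxide betaine, (2S,3S,4S,6R,7S)-3-bromo-6-[(tert-butyldimethylsilyl)oxy]-7,8-dichloro-1-(dimethylsulfonio)-3,7-dimethyl-4-[(triethylsilyl)oxy]octan-2-olate | C[S+](C)C[C@H]([O-])[C@](C)(Br)[C@@H](O[Si](CC)(CC)CC)C[C@@H](O[Si](C)(C)C(C)(C)C)[C@](C)(Cl)CCl | intermediate
22 | (2S)-2-[(2S,3S,5R,6S)-2-bromo-5-[(tert-butyldimethylsilyl)oxy]-6,7-dichloro-6-methyl-3-[(triethylsilyl)oxy]heptan-2-yl]oxirane | C[C@@](Br)([C@@H](O[Si](CC)(CC)CC)C[C@@H](O[Si](C)(C)C(C)(C)C)[C@](C)(Cl)CCl)[C@@H]1CO1 | intermediate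
23 | (2R,3S,5R,6S)-2-bromo-5-[(tert-butyldimethylsilyl)oxy]-6,7-dichloro-6-methyl-2-[(2S)-oxiran-2-yl]heptan-3-ol | C[C@@](Br)([C@@H](O)C[C@@H](O[Si](C)(C)C(C)(C)C)[C@](C)(Cl)CCl)[C@@H]1CO1 | intermediate
24 | C4 trifluoromethanesulfonate of 23 | C[C@@](Br)([C@@H](OS(=O)(=O)C(F)(F)F)C[C@@H](O[Si](C)(C)C(C)(C)C)[C@](C)(Cl)CCl)[C@@H]1CO1 | intermediate
25 | bromonium ion bridging C3 and C4 (bromine anti to the departed triflate) | C[C@@]1([C@@H]2CO2)[Br+][C@@H]1C[C@@H](O[Si](C)(C)C(C)(C)C)[C@](C)(Cl)CCl | intermediate
26 | (2S)-2-[(2R,3R,5R,6S)-3-bromo-5-[(tert-butyldimethylsilyl)oxy]-2,6,7-trichloro-6-methylheptan-2-yl]oxirane | C[C@](Cl)([C@H](Br)C[C@@H](O[Si](C)(C)C(C)(C)C)[C@](C)(Cl)CCl)[C@@H]1CO1 | intermediate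
27 | (2S,3R,5R,6R)-5-bromo-1,2,6-trichloro-2-methyl-6-[(2S)-oxiran-2-yl]heptan-3-ol | C[C@](Cl)([C@H](Br)C[C@@H](O)[C@](C)(Cl)CCl)[C@@H]1CO1 | intermediate
28 | C6 trifluoromethanesulfonate of 27 | C[C@](Cl)([C@H](Br)C[C@@H](OS(=O)(=O)C(F)(F)F)[C@](C)(Cl)CCl)[C@@H]1CO1 | intermediate
29 | chloronium ion bridging C6 and C7 (chlorine anti to the departed triflate) | C[C@](Cl)([C@H](Br)C[C@@H]1[Cl+][C@]1(C)CCl)[C@@H]2CO2 | intermediate
30 | (2S)-2-[(2R,3R,5S,6S)-3,6-dibromo-2,5,7-trichloro-6-methylheptan-2-yl]oxirane | C[C@](Cl)([C@H](Br)C[C@H](Cl)[C@@](C)(Br)CCl)[C@@H]1CO1 | target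

## Step count and least certain steps

Total: 17 steps. Longest linear sequence: 17 steps, from 1 to 30; the route is fully linear.

**Step 13 (key step).** The most likely failure is loss of chemoselectivity. The soft, basic ylide may attack the tertiary bromine or remove HBr before it adds to the carbonyl, and facial selectivity may be eroded if the Cornforth conformer is not dominant.
- Fallback: it sets out from 18. (Phenylsulfanyl)methyllithium (thioanisole, n-BuLi, DABCO, THF, −78 °C), a hard carbanion, should add to the aldehyde under the same 1,2-induction and give the β-hydroxy sulfide F1, which is stable and can be purified from any C2 epimer.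
- S-Methylation (Me3OBF4, CH2Cl2) to the sulfonium salt F2 and brief treatment with aqueous NaOH should close the oxirane, returning to the route at 22.

**Step 17.** The most likely failure is ionisation without clean chlorine participation on the most advanced intermediate. Possible pathways are direct displacement of the triflate by bromide, bromide attack at the oxirane under the mildly acidic conditions, attack at the C6 end of the chloronium ion, or elimination. Chlorine is a weak neighbouring group, and C7 carries an electron-withdrawing CH2Cl.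
- Fallback: the shift is moved ahead of oxirane formation. It sets out from 16, which is protected as the acetonide F3 (2,2-dimethoxypropane, pyridinium p-toluenesulfonate) and desilylated (HF·pyridine) to the alcohol F4.
- Triflation and Bu4NBr should give the rearranged dihalide F5, and aqueous acetic acid the diol F6.
- Oxidation as in step 11 gives the hydroxy aldehyde F7, silylation as in step 12 the aldehyde F8, methylene transfer as in step 13 the oxirane F9, and desilylation as in step 14 the bromohydrin F10.
- The bromine shift as in step 15 then returns to the route at 30.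

**Step 4.** The most likely failure is poor regioselectivity of the epoxide opening. The CH2Cl group destabilises positive charge at C7, so chloride may attack C6, and a more cationic pathway would erode the inversion at C7.
- Fallback: it sets out from 6, whose CH2OH group deactivates C7 less. HCl should open it at the tertiary carbon to the chloro diol F11.
- Selective triflation of the primary hydroxyl (Tf2O, 2,6-lutidine, −78 °C) to F12 and displacement with Bu4NCl under strongly nucleophilic conditions return to the route at 8.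
- This costs one step and requires that direct substitution outrun chlorine participation.

**Step 10.** The most likely failure is opening at the wrong carbon. Magnesium chelated between the primary hydroxyl and the oxirane may steer bromide to the distal C4, or the magnesium bromohydrinate may rearrange on warming.
- Fallback: it sets out from 11 and uses an enolate route. Pinnick oxidation (NaClO2, NaH2PO4, 2-methylbut-2-ene) gives the acid F13.
- Masamune acylation (carbonyldiimidazole, then the magnesium salt made from potassium ethyl methylmalonate and MgCl2) gives the β-keto ester F14.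
- Catalytic asymmetric bromination (Cu(OTf)2, the antipode of 2,2'-isopropylidenebis(4-phenyl-2-oxazoline) that delivers the (2R)-bromide, N-bromosuccinimide) gives F15.
- CBS reduction ((R)-2-methyl-CBS-oxazaborolidine, C18H20BNO, with BH3·SMe2) gives the bromo hydroxy ester F16, and iBu2AlH reduction returns to the route at 16.

## Further compounds

F1 | step 13 | (2S,3S,4S,6R,7S)-3-bromo-6-[(tert-butyldimethylsilyl)oxy]-7,8-dichloro-3,7-dimethyl-1-(phenylsulfanyl)-4-[(triethylsilyl)oxy]octan-2-ol | c1ccccc1SC[C@H](O)[C@](C)(Br)[C@@H](O[Si](CC)(CC)CC)C[C@@H](O[Si](C)(C)C(C)(C)C)[C@](C)(Cl)CCl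
F2 | step 13 | [(2S,3S,4S,6R,7S)-3-bromo-6-[(tert-butyldimethylsilyl)oxy]-7,8-dichloro-2-hydroxy-3,7-dimethyl-4-[(triethylsilyl)oxy]octyl](methyl)phenylsulfonium tetrafluoroborate | C[S+](c1ccccc1)C[C@H](O)[C@](C)(Br)[C@@H](O[Si](CC)(CC)CC)C[C@@H](O[Si](C)(C)C(C)(C)C)[C@](C)(Cl)CCl.F[B-](F)(F)F
F3 | step 17 | (4S,5S)-5-bromo-4-{(2R,3S)-2-[(tert-butyldimethylsilyl)oxy]-3,4-dichloro-3-methylbutyl}-2,2,5-trimethyl-1,3-dioxane | CC1(C)OC[C@](C)(Br)[C@@H](O1)C[C@@H](O[Si](C)(C)C(C)(C)C)[C@](C)(Cl)CCl
F4 | step 17 | (2R,3S)-1-[(4S,5S)-5-bromo-2,2,5-trimethyl-1,3-dioxan-4-yl]-3,4-dichloro-3-methylbutan-2-ol | CC1(C)OC[C@](C)(Br)[C@@H](O1)C[C@@H](O)[C@](C)(Cl)CCl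
F5 | step 17 | (4S,5S)-5-bromo-4-[(2S,3S)-3-bromo-2,4-dichloro-3-methylbutyl]-2,2,5-trimethyl-1,3-dioxane | CC1(C)OC[C@](C)(Br)[C@@H](O1)C[C@H](Cl)[C@@](C)(Br)CCl
F6 | step 17 | (2S,3S,5S,6S)-2,6-dibromo-5,7-dichloro-2,6-dimethylheptane-1,3-diol | OC[C@](C)(Br)[C@@H](O)C[C@H](Cl)[C@@](C)(Br)CCl
F7 | step 17 | (2R,3S,5S,6S)-2,6-dibromo-5,7-dichloro-3-hydroxy-2,6-dimethylheptanal | O=C[C@](C)(Br)[C@@H](O)C[C@H](Cl)[C@@](C)(Br)CCl
F8 | step 17 | (2R,3S,5S,6S)-2,6-dibromo-5,7-dichloro-2,6-dimethyl-3-[(triethylsilyl)oxy]heptanal | O=C[C@](C)(Br)[C@@H](O[Si](CC)(CC)CC)C[C@H](Cl)[C@@](C)(Br)CCl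
F9 | step 17 | (2S)-2-[(2S,3S,5S,6S)-2,6-dibromo-5,7-dichloro-6-methyl-3-[(triethylsilyl)oxy]heptan-2-yl]oxirane | C[C@@](Br)([C@@H](O[Si](CC)(CC)CC)C[C@H](Cl)[C@@](C)(Br)CCl)[C@@H]1CO1
F10 | step 17 | (2R,3S,5S,6S)-2,6-dibromo-5,7-dichloro-6-methyl-2-[(2S)-oxiran-2-yl]heptan-3-ol | C[C@@](Br)([C@@H](O)C[C@H](Cl)[C@@](C)(Br)CCl)[C@@H]1CO1
F11 | step 4 | (2R,3R)-2-chloro-2-methylhex-5-ene-1,3-diol | C=CC[C@@H](O)[C@](C)(Cl)CO
F12 | step 4 | (2R,3R)-2-chloro-3-hydroxy-2-methylhex-5-en-1-yl trifluoromethanesulfonate | C=CC[C@@H](O)[C@](C)(Cl)COS(=O)(=O)C(F)(F)F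
F13 | step 10 | (3R,4S)-3-[(tert-butyldimethylsilyl)oxy]-4,5-dichloro-4-methylpentanoic acid | OC(=O)C[C@@H](O[Si](C)(C)C(C)(C)C)[C@](C)(Cl)CCl
F14 | step 10 | ethyl (5R,6S)-5-[(tert-butyldimethylsilyl)oxy]-6,7-dichloro-2,6-dimethyl-3-oxoheptanoate (C2 epimers) | CCOC(=O)C(C)C(=O)C[C@@H](O[Si](C)(C)C(C)(C)C)[C@](C)(Cl)CCl
F15 | step 10 | ethyl (2R,5R,6S)-2-bromo-5-[(tert-butyldimethylsilyl)oxy]-6,7-dichloro-2,6-dimethyl-3-oxoheptanoate | CCOC(=O)[C@](C)(Br)C(=O)C[C@@H](O[Si](C)(C)C(C)(C)C)[C@](C)(Cl)CCl
F16 | step 10 | ethyl (2R,3S,5R,6S)-2-bromo-5-[(tert-butyldimethylsilyl)oxy]-6,7-dichloro-3-hydroxy-2,6-dimethylheptanoate | CCOC(=O)[C@](C)(Br)[C@@H](O)C[C@@H](O[Si](C)(C)C(C)(C)C)[C@](C)(Cl)CCl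
A1 | alternative 1 | (4S)-4-[(2S)-2-chlorobut-3-en-2-yl]-2,2-dimethyl-1,3-dioxolane | C[C@](Cl)(C=C)[C@@H]1COC(C)(C)O1
A2 | alternative 1 | 4-benzyl-3-(bromochloroacetyl)-1,3-oxazolidin-2-one (auxiliary stereocentre left unspecified in the SMILES of A2 and A3) | O=C(C(Cl)Br)N1C(=O)OCC1Cc1ccccc1
A3 | alternative 1 | 4-benzyl-3-{(2S,4R,5R)-4-bromo-2,5-dichloro-5-[(4S)-2,2-dimethyl-1,3-dioxolan-4-yl]hexanoyl}-1,3-oxazolidin-2-one | C[C@](Cl)([C@H](Br)C[C@H](Cl)C(=O)N1C(=O)OCC1Cc1ccccc1)[C@@H]2COC(C)(C)O2
A4 | alternative 2 | (2R)-2-bromo-2-[(4S)-2,2-dimethyl-1,3-dioxolan-4-yl]propanal oxime | C[C@@](Br)(C=NO)[C@@H]1COC(C)(C)O1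
A5 | alternative 2 | (2R)-2-bromo-2-[(4S)-2,2-dimethyl-1,3-dioxolan-4-yl]propanenitrile oxide | C[C@@](Br)(C#[N+][O-])[C@@H]1COC(C)(C)O1
A6 | alternative 2 | (3S)-3,4-dichloro-3-methylbut-1-ene | C=C[C@](C)(Cl)CCl
A7 | alternative 2 | (5R)-3-{(1R)-1-bromo-1-[(4S)-2,2-dimethyl-1,3-dioxolan-4-yl]ethyl}-5-[(2S)-1,2-dichloropropan-2-yl]-4,5-dihydro-1,2-oxazole | C[C@@](Br)(C1=NO[C@H](C1)[C@](C)(Cl)CCl)[C@@H]2COC(C)(C)O2
A8 | alternative 2 | (2S,5R,6S)-2-bromo-6,7-dichloro-2-[(4S)-2,2-dimethyl-1,3-dioxolan-4-yl]-5-hydroxy-6-methylheptan-3-one | C[C@@](Br)(C(=O)C[C@@H](O)[C@](C)(Cl)CCl)[C@@H]1COC(C)(C)O1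
A9 | alternative 3 | (4S,5S)-5-bromo-4,6-dichloro-5-methylhex-1-ene | C=CC[C@H](Cl)[C@@](C)(Br)CCl
A10 | alternative 3 | (3S,4S)-4-bromo-3,5-dichloro-4-methylpentanal | O=CC[C@H](Cl)[C@@](C)(Br)CCl
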